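## The problem

The target **27** is a coumarin (O1, C2–C8a) whose benzenoid ring is substituted at every carbon but one: an (S)-2-hydroxypropyl chain at C5, methyl groups at C6 and C8, and a hydroxyl at C7. C3 is bonded to C2' of a 6'-methyl-5',6'-dihydropyran-4'-one (O1', C2'=C3', C4' carbonyl, C5'H2, C6'). A synthesis has to build the crowded arene with the side chain meta to both oxygens, close the lactone ring onto it, and attach and close the dihydropyranone at C3. The two stereocentres, the side-chain carbinol (S) and C6' (R), lie far apart on opposite sides of the flat coumarin. Neither can control the other, so each must come from its own enantiopure building block and stay untouched. The dihydropyranone is a cyclic β-alkoxy enone: base can expel O1' from C6' by retro-oxa-Michael opening and scramble C6', so nothing basic may follow its formation. The coumarin itself is a lactone and a Michael acceptor at C4, and the phenol and the alcohol need protection that leaves under acid or fluoride. The two phenolic oxygens of the arene must also be told apart: the future O1 has one ortho methyl, the C7 oxygen has two. The feature that opens the key step is that C4a is the only unsubstituted arene carbon, ortho to the C8a oxygen and para to the C7 oxygen. A one-carbon electrophile tethered through the C8a ester oxygen can therefore only close at C4a, forming C4–C4a and the lactone ring at once.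

## Retrosynthesis

**27 ⇒ 24.** The O1'–C2' enol-ether bond is cut and the three silyl ethers are put back, giving the open-chain δ-silyloxy β-diketone **24**. This cut is preferred because the ring then closes under acid alone, the only reagent class the finished pyranone tolerates. Cutting C5'–C6' instead would create C6' late under catalyst control, and cutting C3–C2' would need a fragile pyranone organometallic. **24** has no pyranone ring and already holds C6' as a silyl ether. The forward reaction must remove the chain TBS group, cyclise through the only six-membered mode, dehydrate, and then take off TIPS and TBDPS without base.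

**24 ⇒ 20 + 23.** The C2'–C3' bond (acyl carbon to methylene) is cut. This splits the molecule at the junction of the two ring systems and places C6' in the five-carbon ketone **23**, which comes in two steps from (R)-pent-4-en-2-ol **21** through silyl ether **22**. The neighbouring cut at C3'–C4' would require an enolate sitting next to the Michael-acceptor coumarin. The forward reaction needs the kinetic methyl enolate of **23**, C- rather than O-acylation, and attack on the acid chloride **20** rather than on C4.

**20 ⇒ 19 ⇒ 18.** No skeletal bond is cut; the acid chloride is traced through acid **19** to ethyl ester **18**, the form in which the key step delivers the C3 carboxyl. The forward steps need a saponification that spares the aryl TIPS ether and a neutral chlorination.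

**18 ⇒ 16.** The C4–C4a bond is cut, which opens the lactone ring into the aryl ethyl ethoxymethylenemalonate **16**. The neighbouring cuts (C3=C4 by Knoevenagel, O1–C2 by lactonisation) both presuppose a separate formylation at the position flanked by the C5 side chain. Here the same carbon arrives already bonded to C3, C2 and the carboxyl, and the hindered C–C bond forms as a six-membered ring closure. **16** has one ring fewer and no new stereocentre. The forward reaction needs the arene to attack the alkoxymethylene carbon rather than an ester carbonyl, and the silyl ethers to survive a Lewis acid.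

**16 ⇒ 13 + 14; 13 ⇒ 11 + 12.** The C3=C4 bond is cut to aryl ethyl malonate **13** and triethyl orthoformate **14**, and the O1–C2 ester bond to phenol **11** and ethyl malonyl chloride **12**. Both reagents are stock chemicals and the order puts the one-carbon unit on last. The forward condensation must not exchange the aryl ester.

**11 ⇒ 10 ⇒ 8.** No skeletal bond is cut; this is the sorting of the two phenols. Every reagent prefers the less hindered hydroxyl, which is the one that must end up free. It is therefore capped first with TBS, the hindered one is capped with TIPS (bis-silyl ether **10**), and the TBS group is then removed selectively. Resorcinol **8** is simpler by two protecting groups.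

**8 ⇒ 7 ⇒ 4 + 5.** The arene is traced to cyclohexane-1,3-dione **7** by adding one H2. The ring is then cut at the bonds that become C5–C6 and C8–C8a of the coumarin, giving enoate **4** and pentan-3-one **5**. This Michael–Claisen cut places both methyl groups, both oxygens and the side chain in one operation. An aromatic starting material with this pattern (side chain meta to both oxygens) is not readily available. The forward reaction needs conjugate addition to outrun γ-deprotonation of **4**.

**4 ⇒ 2 + 3; 2 ⇒ 1.** The C=C bond of the enoate is cut by cross-metathesis to silyl ether **2** and ethyl acrylate **3**, and **2** is the TBDPS ether of (S)-pent-4-en-2-ol **1**. The side-chain stereocentre is thus bought, and it is protected from the first step with a group that lasts to the end.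

## Roads not taken

**Alternative 1:** The strategic step is the annulation that builds the carbocycle. The cut is at the future C5–C6 and C8–C8a bonds. The enolate of pentan-3-one **5** adds to (S)-parasorbic acid **A1** and the re-formed enolate attacks the lactone carbonyl, giving hydroxy-dione **A2** and releasing the side-chain alkoxide.
- Merits: the cyclic enoate **A1** is a better Michael acceptor than an open-chain enoate, and the whole arene skeleton with its stereocentre is formed at once.
- Weak points: **A1** opens to a sorbate on γ-deprotonation; the product has three unprotected hydroxyls to be sorted; and the strategy says nothing about the lactone ring or the C3 substituent, so a formylation of the crowded arene would still be needed.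
- Comparison: the chosen route uses the open-chain relative of this annulation as step 3, so the two plans share this bond construction. **A1** is the more reactive acceptor, and that advantage is real. Against it the chosen plan sets a side chain that is already protected, and a key step that solves the coumarin closure.

**Alternative 2:** The cut is the C5–CH2 bond. 2,4-Dimethoxy-3,5-dimethylbenzoic acid **A3** is alkylated at its only ortho C–H by (S)-propylene oxide **A4** under Pd(OAc)2 (divalent palladium) with a mono-N-protected amino acid ligand. The alkoxide then lactonises to isochromanone **A5**, whose carbonyl carbon sits on the future C4a and can later serve as C4.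
- Merits: no aromatisation, the cheapest possible chiral building block, and the C4–C4a bond exists from the start. In this respect it is better than the chosen plan, which must form that bond on a hindered ring.
- Weak points: **A3** is not a stock compound; the C–H to be activated is flanked by a methyl group; and both oxygens are methyl ethers. The C7 ether would need a boron-halide cleavage before the pyranone exists, followed by re-protection. Reduction of the lactone and a Knoevenagel step would also release the side-chain hydroxyl unprotected in mid-route.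
- Comparison: up to the coumarin ester it is at least as short. The chosen plan sets against it silyl groups that leave under the mild final conditions and a metal-free ring closure that cannot occur at a wrong position.

**Alternative 3:** The cut is at C5'–C6' and O1'–C2'. The 1,3-bis(trimethylsilyloxy)diene **A6** reacts with acetaldehyde **A7** under a chiral Ti(OiPr)4/BINOL Lewis acid (tetravalent titanium) and then acid, giving the bis-TBS ether **A8** of the target with C6' set by the catalyst.
- Merits: the pyranone is made in the most convergent way, no chiral ketone fragment is needed, and either C6' epimer is accessible.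
- Weak points: the small aldehyde **A7** offers little for a catalyst to discriminate, and any leakage gives a diastereomer that differs only at a remote centre and would be hard to remove. **A6** also needs a C-acylation like step 14 plus a double enol silylation, so nothing is saved.
- Comparison: this road concerns only the endgame and is compatible with the chosen key step. It is shorter by the two steps that make **23**. The chosen plan sets against it a C6' configuration fixed by the starting material **21**.

Key step: step 9

Remark on the chemistry: **16** is used as the E/Z mixture (both isomers give **18**); **6**, **7**, **15** and **17** are mixtures at centres that are later destroyed; β-diketones **24** and **25** are drawn as diketo tautomers.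

## Route

Step 1
Reactants: 1 (S)-pent-4-en-2-ol
Product: 2 (S)-tert-butyl(pent-4-en-2-yloxy)diphenylsilane
Conditions: TBDPSCl, imidazole, DMF, 0 °C → rt
Reagents that add atoms: tert-butyl(chloro)diphenylsilane (TBDPSCl), CC(C)(C)[Si](Cl)(c1ccccc1)c1ccccc1
Why: Standard silylation of a secondary alcohol; TBDPS is chosen because it must outlast BF3·OEt2, hot Ac2O and aqueous LiOH later. The stereocentre is not involved.

Step 2
Reactants: 2 (S)-tert-butyl(pent-4-en-2-yloxy)diphenylsilane; 3 ethyl acrylate
Product: 4 ethyl (S,E)-5-(tert-butyldiphenylsilyloxy)hex-2-enoate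
Conditions: 3 (3 equiv), second-generation Grubbs catalyst RuCl2(=CHPh)(H2IMes)(PCy3) (3 mol%), CH2Cl2, 40 °C
Reagents that add atoms: none
Why: Olefin cross-metathesis of a terminal alkene with an acrylate, which is selective for the cross product and the E enoate because the acrylate homodimerises slowly.

Step 3
Reactants: 5 pentan-3-one; 4 ethyl (S,E)-5-(tert-butyldiphenylsilyloxy)hex-2-enoate
Product: 7 5-[(S)-2-(tert-butyldiphenylsilyloxy)propyl]-2,4-dimethylcyclohexane-1,3-dione, via keto ester 6 (not isolated)
Conditions: 5 (2.2 equiv), LiN(iPr)2 (2.1 equiv), THF, −78 °C; then 4, −78 → 0 °C; then rt; aq. HCl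
Reagents that add atoms: none
Why: Consecutive Michael–Claisen annulation of a dialkyl ketone with an enoate: the enolate of 5 adds to C3 of 4 to give 6, the enolate re-forms at the other α-carbon and closes on the ester, and deprotonation of the 2-methyl-1,3-dione drives the sequence. The new ring stereocentres form unselectively and are erased in step 4; the silyloxy carbon is not involved.

Step 4
Reactants: 7 5-[(S)-2-(tert-butyldiphenylsilyloxy)propyl]-2,4-dimethylcyclohexane-1,3-dione
Product: 8 5-[(S)-2-(tert-butyldiphenylsilyloxy)propyl]-2,4-dimethylbenzene-1,3-diol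
Conditions: Pd/C (10 wt% Pd), mesitylene, reflux, N2 sweep
Reagents that add atoms: none
Why: Catalytic dehydrogenation of a dihydroresorcinol over palladium, the reaction type that converts 2-methylcyclohexane-1,3-dione into 2-methylresorcinol; only one H2 is lost. The secondary silyl ether is neither benzylic nor allylic and should be untouched.

Step 5
Reactants: 8 5-[(S)-2-(tert-butyldiphenylsilyloxy)propyl]-2,4-dimethylbenzene-1,3-diol
Product: 10 {5-(tert-butyldimethylsilyloxy)-3-[(S)-2-(tert-butyldiphenylsilyloxy)propyl]-2,6-dimethylphenoxy}triisopropylsilane, via mono-TBS phenol 9 (not isolated)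
Conditions: TBSCl (1.05 equiv), imidazole, CH2Cl2, −20 → 0 °C; then TIPSOTf (1.3 equiv), 2,6-lutidine, 0 °C → rt
Reagents that add atoms: tert-butyl(chloro)dimethylsilane (TBSCl), CC(C)(C)[Si](C)(C)Cl; triisopropylsilyl trifluoromethanesulfonate (TIPSOTf), CC(C)[Si](OS(=O)(=O)C(F)(F)F)(C(C)C)C(C)C
Why: Steric discrimination in phenol silylation: the hydroxyl with one ortho methyl takes the TBS group first, and the stronger silylating agent TIPSOTf then caps the hydroxyl flanked by two methyls.

Step 6
Reactants: 10 {5-(tert-butyldimethylsilyloxy)-3-[(S)-2-(tert-butyldiphenylsilyloxy)propyl]-2,6-dimethylphenoxy}triisopropylsilane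
Product: 11 5-[(S)-2-(tert-butyldiphenylsilyloxy)propyl]-2,4-dimethyl-3-(triisopropylsilyloxy)phenol
Conditions: K2CO3 (0.2 equiv), MeOH/THF, 0 °C → rt
Reagents that add atoms: none
Why: Base-catalysed methanolysis of aryl silyl ethers is much faster for TBS than for TIPS and is slowed further by two ortho substituents, so only the less shielded aryl TBS ether is cleaved. The alkyl TBDPS ether is inert to K2CO3/MeOH.

Step 7
Reactants: 11 5-[(S)-2-(tert-butyldiphenylsilyloxy)propyl]-2,4-dimethyl-3-(triisopropylsilyloxy)phenol; 12 ethyl malonyl chloride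
Product: 13 ethyl 5-[(S)-2-(tert-butyldiphenylsilyloxy)propyl]-2,4-dimethyl-3-(triisopropylsilyloxy)phenyl malonate
Conditions: pyridine, CH2Cl2, 0 °C
Reagents that add atoms: none
Why: Standard O-acylation of a phenol with an acid chloride; only one hydroxyl is free.

Step 8
Reactants: 13 ethyl 5-[(S)-2-(tert-butyldiphenylsilyloxy)propyl]-2,4-dimethyl-3-(triisopropylsilyloxy)phenyl malonate; 14 triethyl orthoformate
Product: 16 1-ethyl 3-{5-[(S)-2-(tert-butyldiphenylsilyloxy)propyl]-2,4-dimethyl-3-(triisopropylsilyloxy)phenyl} 2-(ethoxymethylene)malonate, via diethoxymethyl malonate 15 (not isolated)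
Conditions: 14 (3 equiv), Ac2O (3 equiv), ZnCl2 (1 mol%), 120 °C
Reagents that add atoms: none
Why: Alkoxymethylenation of a malonate with an orthoformate in Ac2O, the reaction that converts diethyl malonate into diethyl ethoxymethylenemalonate: the malonate enol attacks the diethoxycarbenium ion to give acetal 15, which loses ethanol. Ac2O traps the ethanol so that it cannot exchange the aryl ester, and ZnCl2 is kept to a trace so that ring closure waits for step 9.

Step 9
Reactants: 16 1-ethyl 3-{5-[(S)-2-(tert-butyldiphenylsilyloxy)propyl]-2,4-dimethyl-3-(triisopropylsilyloxy)phenyl} 2-(ethoxymethylene)malonate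
Product: 18 ethyl 6,8-dimethyl-2-oxo-5-[(S)-2-(tert-butyldiphenylsilyloxy)propyl]-7-(triisopropylsilyloxy)-2H-chromene-3-carboxylate, via 4-ethoxychromanone 17 (not isolated)
Conditions: BF3·OEt2 (3 equiv), CH2Cl2, 0 °C → rt
Reagents that add atoms: none
Why: BF3 binds the two carbonyl oxygens of the alkylidene malonate in 16 and makes the ethoxymethylene carbon an oxocarbenium-like electrophile. C4a, the only free arene carbon, ortho to the ester oxygen and para to the C7 silyloxy group, attacks it; the σ-complex loses a proton to give 4-ethoxychromanone 17, and BF3-assisted loss of ethanol restores the C3=C4 double bond inside the lactone ring. The closest known reactions are the Pechmann-type condensation of phenols with alkoxymethylenemalonates to coumarin-3-carboxylates and the acid-mediated closure of aryl 3-alkoxyacrylates; here the ester bond is made first (step 7), so the C–C bond formation is intramolecular. The ring closes 6-endo-trig with respect to the C3=C4 bond, after the aryl ester rotates into its s-cis conformer as in any Pechmann closure. No stereocentre is formed, and either geometry of 16 gives the same product because C4 is bonded to C3 in both. The step needs attack at the vinylogous carbon rather than Fries-type attack at an ester carbonyl, which the much higher electrophilicity of the BF3-activated alkoxymethylene carbon should secure. Site selectivity is fixed by the substitution pattern, and survival of the protecting groups by the choice of TIPS on the phenol and TBDPS on the secondary alcohol.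

Step 10
Reactants: 18 ethyl 6,8-dimethyl-2-oxo-5-[(S)-2-(tert-butyldiphenylsilyloxy)propyl]-7-(triisopropylsilyloxy)-2H-chromene-3-carboxylate
Product: 19 6,8-dimethyl-2-oxo-5-[(S)-2-(tert-butyldiphenylsilyloxy)propyl]-7-(triisopropylsilyloxy)-2H-chromene-3-carboxylic acid
Conditions: LiOH (3 equiv), THF/H2O 3:1, 0 °C; then aq. HCl to pH 2
Reagents that add atoms: lithium hydroxide, [Li+].[OH-]
Why: Saponification of an ethyl coumarin-3-carboxylate, the standard route to coumarin-3-carboxylic acids; any hydroxide-opened lactone is an arylidenemalonate in which a carboxyl always lies cis to the phenol, so it recloses on acidification. The aryl TIPS ether, shielded by two ortho methyls, should outlast brief contact with LiOH at 0 °C, and the alkyl TBDPS ether is stable.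

Step 11
Reactants: 19 6,8-dimethyl-2-oxo-5-[(S)-2-(tert-butyldiphenylsilyloxy)propyl]-7-(triisopropylsilyloxy)-2H-chromene-3-carboxylic acid
Product: 20 6,8-dimethyl-2-oxo-5-[(S)-2-(tert-butyldiphenylsilyloxy)propyl]-7-(triisopropylsilyloxy)-2H-chromene-3-carbonyl chloride
Conditions: (COCl)2, DMF (cat.), CH2Cl2, 0 °C → rt; used crude
Reagents that add atoms: oxalyl chloride, ClC(=O)C(=O)Cl
Why: Acid chloride formation with oxalyl chloride and catalytic DMF, mild enough for both silyl ethers.

Step 12
Reactants: 21 (R)-pent-4-en-2-ol
Product: 22 (R)-tert-butyldimethyl(pent-4-en-2-yloxy)silane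
Conditions: TBSCl, imidazole, DMF, 0 °C → rt
Reagents that add atoms: tert-butyl(chloro)dimethylsilane (TBSCl), CC(C)(C)[Si](C)(C)Cl
Why: Standard silylation of a secondary alcohol; TBS is chosen so that acid alone can remove it in step 15.

Step 13
Reactants: 22 (R)-tert-butyldimethyl(pent-4-en-2-yloxy)silane
Product: 23 (R)-4-(tert-butyldimethylsilyloxy)pentan-2-one
Conditions: PdCl2 (10 mol%), CuCl, O2 (1 atm), DMF/H2O 7:1, rt
Reagents that add atoms: water, O
Why: Tsuji–Wacker oxidation of a terminal alkene to the methyl ketone (Markovnikov hydroxypalladation, then β-hydride elimination); the stereocentre is not touched.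

Step 14
Reactants: 23 (R)-4-(tert-butyldimethylsilyloxy)pentan-2-one; 20 6,8-dimethyl-2-oxo-5-[(S)-2-(tert-butyldiphenylsilyloxy)propyl]-7-(triisopropylsilyloxy)-2H-chromene-3-carbonyl chloride
Product: 24 (R)-5-(tert-butyldimethylsilyloxy)-1-{6,8-dimethyl-2-oxo-5-[(S)-2-(tert-butyldiphenylsilyloxy)propyl]-7-(triisopropylsilyloxy)-2H-chromen-3-yl}hexane-1,3-dione
Conditions: 23 (2.2 equiv), LiN(SiMe3)2 (2.2 equiv), THF, −78 °C; then 20 (1.0 equiv), −78 °C; aq. NH4Cl
Reagents that add atoms: none
Why: Claisen-type C-acylation of a kinetic lithium enolate by an acid chloride: LiN(SiMe3)2 at −78 °C deprotonates the methyl group of 23, and the acid chloride is far more electrophilic than C4 or the lactone carbonyl. The second equivalent of enolate is consumed in deprotonating the β-diketone, and the amine by-product is not nucleophilic.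

Step 15
Reactants: 24 (R)-5-(tert-butyldimethylsilyloxy)-1-{6,8-dimethyl-2-oxo-5-[(S)-2-(tert-butyldiphenylsilyloxy)propyl]-7-(triisopropylsilyloxy)-2H-chromen-3-yl}hexane-1,3-dione
Product: 27 7-hydroxy-5-[(S)-2-hydroxypropyl]-6,8-dimethyl-3-[(R)-6-methyl-4-oxo-5,6-dihydro-4H-pyran-2-yl]-2H-chromen-2-one, via hydroxy diketone 25 (not isolated), via bis-silyl dihydropyranone 26 (not isolated)
Conditions: TFA, CH2Cl2 (trace H2O), 0 °C → rt; aqueous work-up; then HF·pyridine, pyridine, THF, 0 °C → rt
Reagents that add atoms: none
Why: Acid removes only the TBS ether; the δ-hydroxy β-diketone 25 closes on the aryl-side carbonyl (6-exo-trig hemiketalisation, the only six-membered mode) and dehydrates to 26, a standard cyclodehydration in which the C6'–O bond is never broken, so the R configuration is kept. Buffered HF·pyridine then cleaves the aryl TIPS and alkyl TBDPS ethers without the base that would open the pyranone.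

## Compound list

1 | (S)-pent-4-en-2-ol | C[C@H](O)CC=C | starting material
2 | (S)-tert-butyl(pent-4-en-2-yloxy)diphenylsilane | C=CC[C@H](C)O[Si](c1ccccc1)(c1ccccc1)C(C)(C)C | intermediate
3 | ethyl acrylate | C=CC(=O)OCC | starting material
4 | ethyl (S,E)-5-(tert-butyldiphenylsilyloxy)hex-2-enoate | CCOC(=O)/C=C/C[C@H](C)O[Si](c1ccccc1)(c1ccccc1)C(C)(C)C | intermediate
5 | pentan-3-one | CCC(=O)CC | starting material
6 | ethyl 3-[(S)-2-(tert-butyldiphenylsilyloxy)propyl]-4-methyl-5-oxoheptanoate (mixture at C3 and C4) | CCOC(=O)CC(C[C@H](C)O[Si](c1ccccc1)(c1ccccc1)C(C)(C)C)C(C)C(=O)CC | intermediate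
7 | 5-[(S)-2-(tert-butyldiphenylsilyloxy)propyl]-2,4-dimethylcyclohexane-1,3-dione (mixture of ring diastereomers) | CC1C(=O)C(C)C(=O)CC1C[C@H](C)O[Si](c1ccccc1)(c1ccccc1)C(C)(C)C | intermediate
8 | 5-[(S)-2-(tert-butyldiphenylsilyloxy)propyl]-2,4-dimethylbenzene-1,3-diol | Cc1c(O)c(C)c(O)cc1C[C@H](C)O[Si](c1ccccc1)(c1ccccc1)C(C)(C)C | intermediate
9 | 3-(tert-butyldimethylsilyloxy)-5-[(S)-2-(tert-butyldiphenylsilyloxy)propyl]-2,6-dimethylphenol | Cc1c(O)c(C)c(O[Si](C)(C)C(C)(C)C)cc1C[C@H](C)O[Si](c1ccccc1)(c1ccccc1)C(C)(C)C | intermediate
10 | {5-(tert-butyldimethylsilyloxy)-3-[(S)-2-(tert-butyldiphenylsilyloxy)propyl]-2,6-dimethylphenoxy}triisopropylsilane | Cc1c(O[Si](C(C)C)(C(C)C)C(C)C)c(C)c(O[Si](C)(C)C(C)(C)C)cc1C[C@H](C)O[Si](c1ccccc1)(c1ccccc1)C(C)(C)C | intermediate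
11 | 5-[(S)-2-(tert-butyldiphenylsilyloxy)propyl]-2,4-dimethyl-3-(triisopropylsilyloxy)phenol | Cc1c(O[Si](C(C)C)(C(C)C)C(C)C)c(C)c(O)cc1C[C@H](C)O[Si](c1ccccc1)(c1ccccc1)C(C)(C)C | intermediate
12 | ethyl malonyl chloride (ethyl 3-chloro-3-oxopropanoate) | CCOC(=O)CC(=O)Cl | starting material
13 | ethyl 5-[(S)-2-(tert-butyldiphenylsilyloxy)propyl]-2,4-dimethyl-3-(triisopropylsilyloxy)phenyl malonate | CCOC(=O)CC(=O)Oc1cc(C[C@H](C)O[Si](c2ccccc2)(c2ccccc2)C(C)(C)C)c(C)c(O[Si](C(C)C)(C(C)C)C(C)C)c1C | intermediate
14 | triethyl orthoformate | CCOC(OCC)OCC | starting material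
15 | 1-ethyl 3-{5-[(S)-2-(tert-butyldiphenylsilyloxy)propyl]-2,4-dimethyl-3-(triisopropylsilyloxy)phenyl} 2-(diethoxymethyl)malonate | CCOC(OCC)C(C(=O)OCC)C(=O)Oc1cc(C[C@H](C)O[Si](c2ccccc2)(c2ccccc2)C(C)(C)C)c(C)c(O[Si](C(C)C)(C(C)C)C(C)C)c1C | intermediate
16 | 1-ethyl 3-{5-[(S)-2-(tert-butyldiphenylsilyloxy)propyl]-2,4-dimethyl-3-(triisopropylsilyloxy)phenyl} 2-(ethoxymethylene)malonate (E/Z mixture) | CCOC=C(C(=O)OCC)C(=O)Oc1cc(C[C@H](C)O[Si](c2ccccc2)(c2ccccc2)C(C)(C)C)c(C)c(O[Si](C(C)C)(C(C)C)C(C)C)c1C | intermediate
17 | ethyl 4-ethoxy-6,8-dimethyl-2-oxo-5-[(S)-2-(tert-butyldiphenylsilyloxy)propyl]-7-(triisopropylsilyloxy)chromane-3-carboxylate | CCOC1c2c(C[C@H](C)O[Si](c3ccccc3)(c3ccccc3)C(C)(C)C)c(C)c(O[Si](C(C)C)(C(C)C)C(C)C)c(C)c2OC(=O)C1C(=O)OCC | intermediate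
18 | ethyl 6,8-dimethyl-2-oxo-5-[(S)-2-(tert-butyldiphenylsilyloxy)propyl]-7-(triisopropylsilyloxy)-2H-chromene-3-carboxylate | CCOC(=O)c1cc2c(C[C@H](C)O[Si](c3ccccc3)(c3ccccc3)C(C)(C)C)c(C)c(O[Si](C(C)C)(C(C)C)C(C)C)c(C)c2oc1=O | intermediate
19 | 6,8-dimethyl-2-oxo-5-[(S)-2-(tert-butyldiphenylsilyloxy)propyl]-7-(triisopropylsilyloxy)-2H-chromene-3-carboxylic acid | OC(=O)c1cc2c(C[C@H](C)O[Si](c3ccccc3)(c3ccccc3)C(C)(C)C)c(C)c(O[Si](C(C)C)(C(C)C)C(C)C)c(C)c2oc1=O | intermediate
20 | 6,8-dimethyl-2-oxo-5-[(S)-2-(tert-butyldiphenylsilyloxy)propyl]-7-(triisopropylsilyloxy)-2H-chromene-3-carbonyl chloride | ClC(=O)c1cc2c(C[C@H](C)O[Si](c3ccccc3)(c3ccccc3)C(C)(C)C)c(C)c(O[Si](C(C)C)(C(C)C)C(C)C)c(C)c2oc1=O | intermediate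
21 | (R)-pent-4-en-2-ol | C[C@@H](O)CC=C | starting material
22 | (R)-tert-butyldimethyl(pent-4-en-2-yloxy)silane | C=CC[C@@H](C)O[Si](C)(C)C(C)(C)C | intermediate
23 | (R)-4-(tert-butyldimethylsilyloxy)pentan-2-one | CC(=O)C[C@@H](C)O[Si](C)(C)C(C)(C)C | intermediate
24 | (R)-5-(tert-butyldimethylsilyloxy)-1-{6,8-dimethyl-2-oxo-5-[(S)-2-(tert-butyldiphenylsilyloxy)propyl]-7-(triisopropylsilyloxy)-2H-chromen-3-yl}hexane-1,3-dione | O=C(CC(=O)C[C@@H](C)O[Si](C)(C)C(C)(C)C)c1cc2c(C[C@H](C)O[Si](c3ccccc3)(c3ccccc3)C(C)(C)C)c(C)c(O[Si](C(C)C)(C(C)C)C(C)C)c(C)c2oc1=O | intermediate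
25 | (R)-5-hydroxy-1-{6,8-dimethyl-2-oxo-5-[(S)-2-(tert-butyldiphenylsilyloxy)propyl]-7-(triisopropylsilyloxy)-2H-chromen-3-yl}hexane-1,3-dione | O=C(CC(=O)C[C@@H](C)O)c1cc2c(C[C@H](C)O[Si](c3ccccc3)(c3ccccc3)C(C)(C)C)c(C)c(O[Si](C(C)C)(C(C)C)C(C)C)c(C)c2oc1=O | intermediate
26 | 6,8-dimethyl-3-[(R)-6-methyl-4-oxo-5,6-dihydro-4H-pyran-2-yl]-5-[(S)-2-(tert-butyldiphenylsilyloxy)propyl]-7-(triisopropylsilyloxy)-2H-chromen-2-one | C[C@@H]1CC(=O)C=C(O1)c1cc2c(C[C@H](C)O[Si](c3ccccc3)(c3ccccc3)C(C)(C)C)c(C)c(O[Si](C(C)C)(C(C)C)C(C)C)c(C)c2oc1=O | intermediate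
27 | 7-hydroxy-5-[(S)-2-hydroxypropyl]-6,8-dimethyl-3-[(R)-6-methyl-4-oxo-5,6-dihydro-4H-pyran-2-yl]-2H-chromen-2-one | Cc1c(O)c(C)c2oc(=O)c(C3=CC(=O)C[C@@H](C)O3)cc2c1C[C@H](C)O | target

## Step count and risks

Total step count: 15. Longest linear sequence: 13 steps (steps 1–11, 14, 15); steps 12–13 form the two-step side branch to **23**.

**Step 9 (key step).** The ring closure may be slow, because the C7 silyloxy group is twisted out of the ring plane by its two ortho methyls and donates less than a free phenol would. BF3-induced cleavage of the aryl ester or loss of a silyl group could then overtake it. Fallback: from **11**, ortho-formylation at the only free position (MgCl2, Et3N, paraformaldehyde, MeCN, reflux) would give the salicylaldehyde 2-hydroxy-3,5-dimethyl-6-[(S)-2-(tert-butyldiphenylsilyloxy)propyl]-4-(triisopropylsilyloxy)benzaldehyde F1. Knoevenagel condensation and lactonisation with diethyl malonate (piperidine, AcOH, EtOH) would return to the route at **18**.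

**Step 3.** γ-Deprotonation of enoate **4** followed by β-elimination of the silyloxide (giving a sorbate) may compete with conjugate addition, and the addition itself may be sluggish for a lithium ketone enolate. Fallback: from **2**, cross-metathesis with pent-1-en-3-one (same catalyst) would give the enone (S,E)-7-(tert-butyldiphenylsilyloxy)oct-4-en-3-one F2. Michael addition of diethyl methylmalonate under catalytic NaOEt, a medium buffered by the malonate and too weakly basic for γ-deprotonation, would give the adduct diethyl 2-methyl-2-[(2S)-2-(tert-butyldiphenylsilyloxy)-6-oxooctan-4-yl]malonate F3. Claisen cyclisation with NaOEt (1 equiv) would give the keto ester ethyl 1,3-dimethyl-2,4-dioxo-6-[(S)-2-(tert-butyldiphenylsilyloxy)propyl]cyclohexane-1-carboxylate F4, and dealkoxycarbonylation (LiCl, wet DMSO, 150 °C) would return to the route at **7**.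

**Step 8.** Exchange of the activated aryl ester with the ethanol released, thermal loss of the phenol through a ketene, or uncontrolled early ring closure may occur at 120 °C. Fallback: from **11**, bypassing **13**. Diethyl ethoxymethylenemalonate would be mono-saponified (KOH, 1 equiv, EtOH, then acid) to the half acid 3-ethoxy-2-(ethoxycarbonyl)acrylic acid F5 and converted with (COCl)2/DMF into the acid chloride ethyl 2-(chlorocarbonyl)-3-ethoxyacrylate F6. Acylation of **11** with it (pyridine, CH2Cl2, 0 °C) would give **16** directly under mild conditions.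

**Step 4.** Transfer of the liberated hydrogen to unreacted dione may cause over-reduction and C–O hydrogenolysis to mono-phenols, and conversion may be incomplete. Fallback: from **7**, the dianion (LiN(iPr)2, 2.2 equiv, THF, −78 → 0 °C) would be selenenylated at the ring CH2 with PhSeCl to give the selenide 5-[(S)-2-(tert-butyldiphenylsilyloxy)propyl]-2,4-dimethyl-6-(phenylselanyl)cyclohexane-1,3-dione F7. Oxidation with H2O2, selenoxide syn-elimination and tautomerisation would return to the route at **8**.

**Step 14.** O-acylation of the enolate, or conjugate addition of the excess enolate to C4 of the coumarin, may compete with C-acylation. Fallback: from **20**, reduction with Bu3SnH and Pd(PPh3)4 (zerovalent palladium) would give the aldehyde 6,8-dimethyl-2-oxo-5-[(S)-2-(tert-butyldiphenylsilyloxy)propyl]-7-(triisopropylsilyloxy)-2H-chromene-3-carbaldehyde F8. Aldol addition of the lithium enolate of **23** at −78 °C would give the β-hydroxy ketone (5R)-5-(tert-butyldimethylsilyloxy)-1-hydroxy-1-{6,8-dimethyl-2-oxo-5-[(S)-2-(tert-butyldiphenylsilyloxy)propyl]-7-(triisopropylsilyloxy)-2H-chromen-3-yl}hexan-3-one F9, and Dess–Martin oxidation would return to the route at **24**.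

**Step 10.** Hydroxide may cleave the aryl TIPS ether, since the 7-oxycoumarin phenoxide is a good leaving group. Fallback: from **18**, saponification would be run to completion to the hydroxy acid 7-hydroxy-6,8-dimethyl-2-oxo-5-[(S)-2-(tert-butyldiphenylsilyloxy)propyl]-2H-chromene-3-carboxylic acid F10. Double silylation (TIPSOTf, 2.5 equiv, 2,6-lutidine) would give the silyl ether silyl ester triisopropylsilyl 6,8-dimethyl-2-oxo-5-[(S)-2-(tert-butyldiphenylsilyloxy)propyl]-7-(triisopropylsilyloxy)-2H-chromene-3-carboxylate F11, and selective hydrolysis of the labile silyl ester (AcOH/THF/H2O) would return to the route at **19**.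

## Further compounds

F1 | step 9 | 2-hydroxy-3,5-dimethyl-6-[(S)-2-(tert-butyldiphenylsilyloxy)propyl]-4-(triisopropylsilyloxy)benzaldehyde | O=Cc1c(O)c(C)c(O[Si](C(C)C)(C(C)C)C(C)C)c(C)c1C[C@H](C)O[Si](c1ccccc1)(c1ccccc1)C(C)(C)C
F2 | step 3 | (S,E)-7-(tert-butyldiphenylsilyloxy)oct-4-en-3-one | CCC(=O)/C=C/C[C@H](C)O[Si](c1ccccc1)(c1ccccc1)C(C)(C)C
F3 | step 3 | diethyl 2-methyl-2-[(2S)-2-(tert-butyldiphenylsilyloxy)-6-oxooctan-4-yl]malonate | CCOC(=O)C(C)(C(=O)OCC)C(CC(=O)CC)C[C@H](C)O[Si](c1ccccc1)(c1ccccc1)C(C)(C)C
F4 | step 3 | ethyl 1,3-dimethyl-2,4-dioxo-6-[(S)-2-(tert-butyldiphenylsilyloxy)propyl]cyclohexane-1-carboxylate | CCOC(=O)C1(C)C(=O)C(C)C(=O)CC1C[C@H](C)O[Si](c1ccccc1)(c1ccccc1)C(C)(C)C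
F5 | step 8 | 3-ethoxy-2-(ethoxycarbonyl)acrylic acid | CCOC=C(C(=O)O)C(=O)OCC
F6 | step 8 | ethyl 2-(chlorocarbonyl)-3-ethoxyacrylate | CCOC=C(C(=O)Cl)C(=O)OCC
F7 | step 4 | 5-[(S)-2-(tert-butyldiphenylsilyloxy)propyl]-2,4-dimethyl-6-(phenylselanyl)cyclohexane-1,3-dione | CC1C(=O)C(C)C(=O)C([Se]c2ccccc2)C1C[C@H](C)O[Si](c1ccccc1)(c1ccccc1)C(C)(C)C
F8 | step 14 | 6,8-dimethyl-2-oxo-5-[(S)-2-(tert-butyldiphenylsilyloxy)propyl]-7-(triisopropylsilyloxy)-2H-chromene-3-carbaldehyde | O=Cc1cc2c(C[C@H](C)O[Si](c3ccccc3)(c3ccccc3)C(C)(C)C)c(C)c(O[Si](C(C)C)(C(C)C)C(C)C)c(C)c2oc1=O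
F9 | step 14 | (5R)-5-(tert-butyldimethylsilyloxy)-1-hydroxy-1-{6,8-dimethyl-2-oxo-5-[(S)-2-(tert-butyldiphenylsilyloxy)propyl]-7-(triisopropylsilyloxy)-2H-chromen-3-yl}hexan-3-one | OC(CC(=O)C[C@@H](C)O[Si](C)(C)C(C)(C)C)c1cc2c(C[C@H](C)O[Si](c3ccccc3)(c3ccccc3)C(C)(C)C)c(C)c(O[Si](C(C)C)(C(C)C)C(C)C)c(C)c2oc1=O
F10 | step 10 | 7-hydroxy-6,8-dimethyl-2-oxo-5-[(S)-2-(tert-butyldiphenylsilyloxy)propyl]-2H-chromene-3-carboxylic acid | OC(=O)c1cc2c(C[C@H](C)O[Si](c3ccccc3)(c3ccccc3)C(C)(C)C)c(C)c(O)c(C)c2oc1=O
F11 | step 10 | triisopropylsilyl 6,8-dimethyl-2-oxo-5-[(S)-2-(tert-butyldiphenylsilyloxy)propyl]-7-(triisopropylsilyloxy)-2H-chromene-3-carboxylate | CC(C)[Si](OC(=O)c1cc2c(C[C@H](C)O[Si](c3ccccc3)(c3ccccc3)C(C)(C)C)c(C)c(O[Si](C(C)C)(C(C)C)C(C)C)c(C)c2oc1=O)(C(C)C)C(C)C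
A1 | alternative 1 | (S)-parasorbic acid, (S)-6-methyl-5,6-dihydro-2H-pyran-2-one | C[C@H]1CC=CC(=O)O1
A2 | alternative 1 | 5-[(S)-2-hydroxypropyl]-2,4-dimethylcyclohexane-1,3-dione | CC1C(=O)C(C)C(=O)CC1C[C@H](C)O
A3 | alternative 2 | 2,4-dimethoxy-3,5-dimethylbenzoic acid | OC(=O)c1cc(C)c(OC)c(C)c1OC
A4 | alternative 2 | (S)-propylene oxide | C[C@H]1CO1
A5 | alternative 2 | (S)-6,8-dimethoxy-3,5,7-trimethylisochroman-1-one | Cc1c(OC)c(C)c(OC)c2c1C[C@H](C)OC2=O
A6 | alternative 3 | 3-[1,3-bis(trimethylsilyloxy)buta-1,3-dien-1-yl]-7-(tert-butyldimethylsilyloxy)-5-[(S)-2-(tert-butyldimethylsilyloxy)propyl]-6,8-dimethyl-2H-chromen-2-one | C=C(O[Si](C)(C)C)C=C(O[Si](C)(C)C)c1cc2c(C[C@H](C)O[Si](C)(C)C(C)(C)C)c(C)c(O[Si](C)(C)C(C)(C)C)c(C)c2oc1=O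
A7 | alternative 3 | acetaldehyde | CC=O
A8 | alternative 3 | bis(tert-butyldimethylsilyl) ether of the target | Cc1c(O[Si](C)(C)C(C)(C)C)c(C)c2oc(=O)c(C3=CC(=O)C[C@@H](C)O3)cc2c1C[C@H](C)O[Si](C)(C)C(C)(C)C
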